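## Retrosynthetic overview

1. The methylene bridge is cut last: the target comes from the chromene Mannich base 11 (fragment 1) and propionylfilicinic acid 14 (fragment 2), joined through an ortho-quinone methide.
2. The pyran ring of fragment 1 is cut at C2–C3 and C4–C4a: aryl isopropenyl ether 5 plus vinyl acetate as the C3–C4 unit, joined by an acid-catalysed cationic formal [4+2] annulation with loss of AcOH.
3. Enabling feature: ether oxygen O1 sits on the phloroglucinol ring between the acetyl-bearing C8 and the only free ortho carbon C4a, which is flanked by O1 and the 5-oxygen and is para to the 7-hydroxyl. C2 is at the acetone oxidation level, so the O1=C2 oxocarbenium ion and the C8a=C4a arene bond act together as a cationic 2-oxadiene.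
4. Ether 5 comes from 2,4,6-trihydroxyacetophenone by 4-O-silylation and Chan–Lam O-isopropenylation; 14 comes from 2,4,6-trihydroxypropiophenone by dearomatising gem-C-methylation.
5. Ring order: the aromatic ring is bought, the pyran ring is formed in step 3, the filicinic ring is made from a second bought arene in step 6, and the two ring systems are joined in step 7.

Key step: step 3

Remark on the chemistry: the target has no stereocentre, and its filicinic ring is taken as the freely interconverting enol tautomer drawn. Compound 1 is sold as the monohydrate and is dried (toluene azeotrope) before use.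

## Route

Step 1
Reactants: 1 1-(2,4,6-trihydroxyphenyl)ethan-1-one; 2 triisopropylsilyl chloride
Product: 3 1-[2,6-dihydroxy-4-(triisopropylsilyloxy)phenyl]ethan-1-one
Conditions: TIPSCl (1.05 equiv), imidazole (2.2 equiv), DMF, 0 °C
Reagents that add atoms: triisopropylsilyl chloride 2, CC(C)[Si](Cl)(C(C)C)C(C)C
Why: Silyl ether formation; the 4-hydroxyl is the most acidic and the only one neither hydrogen-bonded to nor flanked by the acetyl group, so the bulky silyl chloride should react there first.

Step 2
Reactants: 3 1-[2,6-dihydroxy-4-(triisopropylsilyloxy)phenyl]ethan-1-one; 4 4,4,5,5-tetramethyl-2-(prop-1-en-2-yl)-1,3,2-dioxaborolane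
Product: 5 1-[2-hydroxy-6-(prop-1-en-2-yloxy)-4-(triisopropylsilyloxy)phenyl]ethan-1-one
Conditions: Cu(OAc)2 (30 mol%), pyridine (3 equiv), 4 Å MS, CH2Cl2, O2 (1 atm), rt
Reagents that add atoms: isopropenylboronic acid pinacol ester 4, CC(=C)B1OC(C)(C)C(C)(C)O1
Why: Chan–Lam oxidative C–O coupling of a phenol with an alkenylboronate (copper phenoxide, transmetalation, reductive elimination from trivalent copper, reoxidation by O2); the two free hydroxyls are equivalent, and after the first coupling the remaining one is deactivated by its hydrogen bond to the acetyl group.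

Step 3
Reactants: 5 1-[2-hydroxy-6-(prop-1-en-2-yloxy)-4-(triisopropylsilyloxy)phenyl]ethan-1-one; 6 vinyl acetate
Product: 8 1-[7-hydroxy-2,2-dimethyl-5-(triisopropylsilyloxy)-2H-chromen-8-yl]ethan-1-one, via 4-acetoxychroman 7 (not isolated)
Conditions: HNTf2 (5 mol%), vinyl acetate (20 equiv), CH2Cl2 (0.02 M, slow addition of 5), 4 Å MS, −40 to 0 °C; then Et3N
Reagents that add atoms: vinyl acetate 6, CC(=O)OC=C
Why: Proposed new method: protonation of the isopropenyl ether of 5 gives a tertiary aryloxycarbenium ion at the future C2, the methylene carbon of 6 adds to it (C2–C3 bond), the resulting acetoxycarbenium ion at C4 is attacked by the only free ring carbon ortho to the ether oxygen (C4–C4a bond) to give 7, and 7 ionises under the same acid to the trioxygenated benzylic cation, which loses the C3 proton to give 8 and acetic acid. The closest known reaction type is the oxa-Povarov reaction (formal [4+2] cycloaddition of aryloxycarbenium ions from aldehyde-derived mixed acetals with alkenes to give chromans), together with the acid-mediated addition of enol esters to oxocarbenium ions; new here are the ketone-derived cation, its generation from an aryl enol ether and the elimination to the 2H-chromene in the same flask. The pyran ring closes by a 6-exo-trig Friedel–Crafts attack of the arene on the acetoxycarbenium carbon. The C4 stereocentre of 7 forms as a racemate and is erased in the elimination, so no stereocentre has to be controlled. The step needs protonation of 5 in preference to 6, which the far lower basicity of the enol ester double bond should secure, and a single closure site, which is secured because the other ortho carbon carries the acetyl group. The acetyl oxygen is held in a hydrogen bond to the free phenol and should not capture the cation, and the large excess of 6 at high dilution of 5 should suppress self-addition of 5.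

Step 4
Reactants: 8 1-[7-hydroxy-2,2-dimethyl-5-(triisopropylsilyloxy)-2H-chromen-8-yl]ethan-1-one
Product: 9 1-(5,7-dihydroxy-2,2-dimethyl-2H-chromen-8-yl)ethan-1-one
Conditions: TBAF (1.1 equiv), AcOH (1.1 equiv), THF, 0 °C
Reagents that add atoms: none
Why: Fluoride-mediated cleavage of an aryl silyl ether, buffered with AcOH; the chromene double bond and the ketone are inert to these conditions.

Step 5
Reactants: 9 1-(5,7-dihydroxy-2,2-dimethyl-2H-chromen-8-yl)ethan-1-one; 10 N,N-dimethylmethyleneiminium iodide (Eschenmoser's salt)
Product: 11 1-{6-[(dimethylamino)methyl]-5,7-dihydroxy-2,2-dimethyl-2H-chromen-8-yl}ethan-1-one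
Conditions: Me2N=CH2 I (1.05 equiv), Et3N (1.0 equiv), CH2Cl2, 0 °C to rt
Reagents that add atoms: Eschenmoser's salt 10, C=[N+](C)C.[I-]
Why: Phenolic Mannich reaction with a preformed iminium salt at C6, the only free ring carbon, which is flanked by two hydroxyls and is far more nucleophilic than the chromene double bond or the ketone enol.

Step 6
Reactants: 12 1-(2,4,6-trihydroxyphenyl)propan-1-one; 13 iodomethane
Product: 14 3,5-dihydroxy-4,4-dimethyl-2-propanoylcyclohexa-2,5-dien-1-one (propionylfilicinic acid)
Conditions: NaOMe (3 equiv), MeI (2.5 equiv), MeOH, 0 °C to rt; then 1 M HCl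
Reagents that add atoms: iodomethane 13, CI
Why: Dearomatising gem-C-methylation of an acylphloroglucinol, the classical entry to acylfilicinic acids; the phenoxide is alkylated at a ring carbon between two oxygens and the second methyl should enter the same, now more nucleophilic, carbon.

Step 7
Reactants: 11 1-{6-[(dimethylamino)methyl]-5,7-dihydroxy-2,2-dimethyl-2H-chromen-8-yl}ethan-1-one; 14 3,5-dihydroxy-4,4-dimethyl-2-propanoylcyclohexa-2,5-dien-1-one
Product: 16 2-[(8-acetyl-5,7-dihydroxy-2,2-dimethyl-2H-chromen-6-yl)methyl]-3,5-dihydroxy-4,4-dimethyl-6-propanoylcyclohexa-2,5-dien-1-one (target), via ortho-quinone methide 15 (not isolated)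
Conditions: 11 (1.0 equiv), 14 (1.1 equiv), toluene, 80 °C, N2
Reagents that add atoms: none
Why: Mannich-base alkylation; the acidic triketone 14 protonates the amine, loss of Me2NH gives ortho-quinone methide 15, and the filicinate adds to its exocyclic carbon in a Michael reaction through its only free ring carbon, which forms the methylene bridge.

## Compound list

1 | 1-(2,4,6-trihydroxyphenyl)ethan-1-one | CC(=O)c1c(O)cc(O)cc1O | starting material
2 | triisopropylsilyl chloride | CC(C)[Si](Cl)(C(C)C)C(C)C | starting material
3 | 1-[2,6-dihydroxy-4-(triisopropylsilyloxy)phenyl]ethan-1-one | CC(=O)c1c(O)cc(O[Si](C(C)C)(C(C)C)C(C)C)cc1O | intermediate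
4 | 4,4,5,5-tetramethyl-2-(prop-1-en-2-yl)-1,3,2-dioxaborolane | CC(=C)B1OC(C)(C)C(C)(C)O1 | starting material
5 | 1-[2-hydroxy-6-(prop-1-en-2-yloxy)-4-(triisopropylsilyloxy)phenyl]ethan-1-one | CC(=O)c1c(O)cc(O[Si](C(C)C)(C(C)C)C(C)C)cc1OC(C)=C | intermediate
6 | vinyl acetate | CC(=O)OC=C | starting material
7 | 8-acetyl-7-hydroxy-2,2-dimethyl-5-(triisopropylsilyloxy)-3,4-dihydro-2H-chromen-4-yl acetate (racemic, not isolated) | CC(=O)OC1CC(C)(C)Oc2c(C(C)=O)c(O)cc(O[Si](C(C)C)(C(C)C)C(C)C)c12 | intermediate
8 | 1-[7-hydroxy-2,2-dimethyl-5-(triisopropylsilyloxy)-2H-chromen-8-yl]ethan-1-one | CC(=O)c1c(O)cc(O[Si](C(C)C)(C(C)C)C(C)C)c2C=CC(C)(C)Oc12 | intermediate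
9 | 1-(5,7-dihydroxy-2,2-dimethyl-2H-chromen-8-yl)ethan-1-one | CC(=O)c1c(O)cc(O)c2C=CC(C)(C)Oc12 | intermediate
10 | N,N-dimethylmethyleneiminium iodide | C=[N+](C)C.[I-] | starting material
11 | 1-{6-[(dimethylamino)methyl]-5,7-dihydroxy-2,2-dimethyl-2H-chromen-8-yl}ethan-1-one | CC(=O)c1c(O)c(CN(C)C)c(O)c2C=CC(C)(C)Oc12 | intermediate
12 | 1-(2,4,6-trihydroxyphenyl)propan-1-one | CCC(=O)c1c(O)cc(O)cc1O | starting material
13 | iodomethane | CI | starting material
14 | 3,5-dihydroxy-4,4-dimethyl-2-propanoylcyclohexa-2,5-dien-1-one | CCC(=O)C1=C(O)C(C)(C)C(O)=CC1=O | intermediate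
15 | 8-acetyl-7-hydroxy-2,2-dimethyl-6-methylidene-2H-chromen-5(6H)-one (not isolated) | CC(=O)C1=C(O)C(=C)C(=O)C2=C1OC(C)(C)C=C2 | intermediate
16 | 2-[(8-acetyl-5,7-dihydroxy-2,2-dimethyl-2H-chromen-6-yl)methyl]-3,5-dihydroxy-4,4-dimethyl-6-propanoylcyclohexa-2,5-dien-1-one | CCC(=O)C1=C(O)C(C)(C)C(O)=C(Cc2c(O)c3c(c(C(C)=O)c2O)OC(C)(C)C=C3)C1=O | target

## Step count and risks

Total step count: 7. Longest linear sequence: 6 steps (steps 1, 2, 3, 4, 5 and 7); step 6 is the one-step branch to fragment 2.

Steps most likely to fail:

1. Step 3 (proposed new method). The cation may be diverted in three ways: cationic self-addition of the enol ether instead of capture by vinyl acetate; capture by the acetyl oxygen followed by closure through the ketone enol carbon on the wrong side of the ether oxygen (a Petasis–Ferrier-type course); or re-ionisation of the chromene at C4 in the acid medium with oligomerisation. Fallback with known chemistry: the route sets out from 3 and skips step 2. Compound 3 is condensed with 3-methylbut-2-enal under ethylenediammonium diacetate catalysis in refluxing toluene. A Knoevenagel-type condensation at the free ring carbon should give the dienone (ortho-quinone methide) 2-acetyl-3-hydroxy-6-(3-methylbut-2-en-1-ylidene)-5-(triisopropylsilyloxy)cyclohexa-2,4-dien-1-one F1, which closes by oxa-6π electrocyclisation. Because the 4-oxygen is silylated, only the oxygen next to the acetyl group can become the ring oxygen, so the fallback comes back to the route at 8.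

2. Step 2. The chelating ortho-hydroxyacetophenone unit may sequester the copper so that transmetalation stalls, or a second etherification may follow the first. Fallback: the route sets out from 3 and uses iridium-catalysed transfer alkenylation with isopropenyl acetate ([Ir(cod)Cl]2, a complex of monovalent iridium, Na2CO3, toluene, 100 °C). This is an addition–elimination on the enol ester, not an oxidative C–O coupling, and it comes back to the route at 5 (no new compound, F0).

3. Step 7. Retro-Mannich exchange may scramble the aminomethyl group between the two partners and give the two symmetrical dimers; the ortho-quinone methide may also add to the chromene double bond. Fallback: the route sets out from 9 (skipping step 5) and 14, which are condensed in one pot with one equivalent of aqueous formaldehyde and NaOH in water–THF at rt, the classical methylene bridging of acylphloroglucinols. The mixed dimer is separated from the symmetrical dimers by chromatography, and the fallback comes back to the route at 16 (no new compound, F0).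

Further compounds
F1 | step 3 | 2-acetyl-3-hydroxy-6-(3-methylbut-2-en-1-ylidene)-5-(triisopropylsilyloxy)cyclohexa-2,4-dien-1-one | CC(=O)C1=C(O)C=C(O[Si](C(C)C)(C(C)C)C(C)C)C(=CC=C(C)C)C1=O
F0 | step 2 | none | none
F0 | step 7 | none | none
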